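Lignan numbering used below: ring A, C7, C8, C9 are the fused arene, its CH2, the next CH and its CH2OH; ring C, C7', C8', C9' are the pendant aryl, the aryl-bearing CH, the next CH and its CH2OSO3H; ring B is the new carbocycle.
Retrosynthesis: cut C2(ring A)–C7' last; put back a C7'–O9 ether (a tetrahydrofuran that stores C7' as a benzylic ether and hides O9); then cut O9'–S, that ether, C7'–C8' (aldol) and C7=C8 (Stobbe).
Forward: Stobbe condensation of benzyl-protected syringaldehyde with dimethyl succinate, asymmetric hydrogenation and lactonisation give the C8 lactone; aldol with a second equivalent of the same aldehyde, reduction and mild acid close the temporary tetrahydrofuran; the only free hydroxyl (O9'–H) is sulfated, the benzyl ethers are removed, and acid isomerises the sulfated ether into the target.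
Enabling feature: the free para-hydroxyl of ring C lets C7' ionise to a para-quinone methide; C2/C6 of ring A are each ortho and para to a methoxy group; O9 sits 1,4 to C7', so the ether ring opens exactly where ring B must close and the sulfate can only be on O9'.
Stereochemistry: C8 from the Rh-catalysed hydrogenation, C8' from the trans-selective lactone aldol (substrate control), C7' from the ring closure itself (aryl trans to the C8' substituent).

Key step: step 9

Assumption: sulfate monoesters are drawn and named as neutral hydrogen sulfates; in the flask the sulfated intermediates are handled as sodium salts, and the target is released from its salt on an acidic ion-exchange resin in the last work-up.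
Assumption: [Rh(cod)((R,R)-Et-DuPhos)]BF4 is taken to give the (S)-succinate half-ester, by analogy with the usual sense of this catalyst class on itaconates (recalled, not checked); if a trial run shows the opposite sense, the (S,S)-ligand is used and nothing else changes.

Step 1
Reactants: 1 4-(benzyloxy)-3,5-dimethoxybenzaldehyde; 2 dimethyl succinate
Product: 3 (3E)-4-[4-(benzyloxy)-3,5-dimethoxyphenyl]-3-(methoxycarbonyl)but-3-enoic acid
Conditions: NaOMe (1.5 equiv), MeOH, reflux; then aq. HCl
Reagents that add atoms: none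
Why: Stobbe condensation, in which the succinate enolate adds to the aldehyde, the aldolate lactonises onto the distal ester and E1cB opening of the paraconate should give the (E)-alkylidene half-ester with the free acid on the CH2 arm; no stereocentre is formed.

Step 2
Reactants: 3 (3E)-4-[4-(benzyloxy)-3,5-dimethoxyphenyl]-3-(methoxycarbonyl)but-3-enoic acid
Product: 4 (3S)-4-[4-(benzyloxy)-3,5-dimethoxyphenyl]-3-(methoxycarbonyl)butanoic acid
Conditions: H2 (5 bar), [Rh(cod)((R,R)-Et-DuPhos)]BF4 (1 mol%), NaOMe (10 mol%), MeOH, rt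
Reagents that add atoms: none
Why: Catalytic asymmetric hydrogenation of a Stobbe-derived itaconate half-ester, bound to rhodium through the alkene and the carboxylate, should set C8 as (S) by catalyst control, and the homogeneous catalyst leaves the benzyl ether intact.

Step 3
Reactants: 4 (3S)-4-[4-(benzyloxy)-3,5-dimethoxyphenyl]-3-(methoxycarbonyl)butanoic acid
Product: 6 (4S)-4-[4-(benzyloxy)-3,5-dimethoxybenzyl]dihydrofuran-2(3H)-one, via hydroxy acid 5 (not isolated)
Conditions: LiOH (1.0 equiv), MeOH, then evaporate; LiBH4 (2 equiv), THF, 0 °C to rt; then 2 M HCl, rt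
Reagents that add atoms: none
Why: Chemoselective borohydride reduction of the ester beside the inert lithium carboxylate, followed by acid-catalysed γ-lactonisation, should place the benzyl group at the β-carbon of the lactone without touching the C8 centre.

Step 4
Reactants: 6 (4S)-4-[4-(benzyloxy)-3,5-dimethoxybenzyl]dihydrofuran-2(3H)-one; 1 4-(benzyloxy)-3,5-dimethoxybenzaldehyde
Product: 7 (3R,4S)-4-[4-(benzyloxy)-3,5-dimethoxybenzyl]-3-{[4-(benzyloxy)-3,5-dimethoxyphenyl](hydroxy)methyl}dihydrofuran-2(3H)-one (both carbinol epimers)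
Conditions: LiN(iPr)2 (1.1 equiv), THF, −78 °C; then 1, −78 °C; aq. NH4Cl
Reagents that add atoms: none
Why: Aldol addition of the lithium enolate of a β-substituted γ-butyrolactone, where the aldehyde should enter anti to the C8 benzyl group and so set C8' trans to it; the carbinol centre C7' forms as a mixture that does not matter because it is ionised in steps 6 and 9.

Step 5
Reactants: 7 (3R,4S)-aldol lactone
Product: 8 (2S,3S)-2-{[4-(benzyloxy)-3,5-dimethoxyphenyl](hydroxy)methyl}-3-[4-(benzyloxy)-3,5-dimethoxybenzyl]butane-1,4-diol (both carbinol epimers)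
Conditions: LiAlH4 (2 equiv), THF, 0 °C; H2O/aq. NaOH work-up
Reagents that add atoms: none
Why: Hydride reduction of the lactone to the 1,4-diol at low temperature should outrun retro-aldol cleavage and leaves C8 and C8' untouched.

Step 6
Reactants: 8 (2S,3S)-triol
Product: 9 [(2R,3S,4S)-2-[4-(benzyloxy)-3,5-dimethoxyphenyl]-4-[4-(benzyloxy)-3,5-dimethoxybenzyl]tetrahydrofuran-3-yl]methanol
Conditions: camphorsulfonic acid (10 mol%), CH2Cl2, 0 °C to rt
Reagents that add atoms: none
Why: Acid-catalysed SN1 cycloetherification, in which the para-alkoxybenzyl cation at C7' is captured by O9–H in a five-membered ring (O9'–H could only give an oxetane and stays free) and should settle as the 2,3-trans ether; with ring C still benzyl-capped, a catalytic weak acid should not drive the slower C–C closure, and either C7' epimer serves later.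

Step 7
Reactants: 9 tetrahydrofuran alcohol
Product: 10 [(2R,3S,4S)-2-[4-(benzyloxy)-3,5-dimethoxyphenyl]-4-[4-(benzyloxy)-3,5-dimethoxybenzyl]tetrahydrofuran-3-yl]methyl hydrogen sulfate
Conditions: SO3·pyridine (3 equiv), pyridine, rt; then Dowex 50W (Na+ form)
Reagents that add atoms: sulfur trioxide–pyridine complex, O=S(=O)([O-])[n+]1ccccc1
Why: O-sulfation with SO3·pyridine can only occur at O9'–H, because both phenols are benzyl ethers and O9 is locked in the ether ring, so the regiochemistry of the sulfate is fixed by construction.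

Step 8
Reactants: 10 dibenzyl tetrahydrofuran sulfate
Product: 11 [(2R,3S,4S)-4-(4-hydroxy-3,5-dimethoxybenzyl)-2-(4-hydroxy-3,5-dimethoxyphenyl)tetrahydrofuran-3-yl]methyl hydrogen sulfate
Conditions: H2 (1 atm), 10% Pd/C, MeOH/EtOAc, rt, stopped after uptake of 2 equiv
Reagents that add atoms: none
Why: Hydrogenolysis of aryl benzyl ethers over Pd/C, which under neutral conditions (sodium salt, no acid) should be much faster than cleavage of the benzylic C7'–O9 ring bond, as is usual for benzyl-protected 2-aryltetrahydrofuran lignans.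

Step 9
Reactants: 11 bisphenol tetrahydrofuran sulfate
Product: 13 [(1R,2S,3S)-7-hydroxy-1-(4-hydroxy-3,5-dimethoxyphenyl)-3-(hydroxymethyl)-6,8-dimethoxy-1,2,3,4-tetrahydronaphthalen-2-yl]methyl hydrogen sulfate, via para-quinone methide 12 (not isolated)
Conditions: CF3CO2H (5 vol%), (CF3)2CHOH, 5 mM, 0 °C to rt; then Dowex 50W (H+ form), MeOH/H2O, 0 °C, freeze-dry
Reagents that add atoms: none
Why: Acid protonates the ring oxygen and the free para-hydroxyl of ring C pushes the C7'–O9 bond open to the protonated para-quinone methide 12, which frees O9–H; C2 of ring A, ortho and para to its methoxy groups, then adds to C7' and rearomatisation should give 13. The closest known reaction type is the acid-catalysed rearrangement of lariciresinol-type 7',9-epoxylignans into cyclolariciresinol-type aryltetralins. Ring B closes in a 6-exo-trig mode, with the exocyclic C7'=C1' bond of the quinone methide as acceptor. The new stereocentre C7' is controlled by C8': in the chair-like transition state the C8 and C8' substituents are trans-diequatorial and the quinoid ring takes the pseudo-equatorial position, so the aryl group should end up trans to the C9' sulfatoxymethyl group (7'R). The step needs C- over O-capture of the quinone methide and survival of the sulfate: capture by O9 (back to 11 or its C7' epimer) or by the sulfate oxygen is reversible while C–C formation is not, the two ortho carbons of ring A are equivalent so only one regioisomer can form, and a primary alkyl sulfate monoester should tolerate dilute acid at room temperature. Because O9 stays in the ether until this moment, the step also delivers the free C9 hydroxymethyl group next to the already sulfated C9'.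

Compound list
1 | 4-(benzyloxy)-3,5-dimethoxybenzaldehyde | COc1cc(C=O)cc(OC)c1OCc1ccccc1 | starting material
2 | dimethyl succinate | COC(=O)CCC(=O)OC | starting material
3 | (3E)-4-[4-(benzyloxy)-3,5-dimethoxyphenyl]-3-(methoxycarbonyl)but-3-enoic acid | COC(=O)/C(CC(=O)O)=C/c1cc(OC)c(OCc2ccccc2)c(OC)c1 | intermediate
4 | (3S)-4-[4-(benzyloxy)-3,5-dimethoxyphenyl]-3-(methoxycarbonyl)butanoic acid | COc1cc(C[C@H](C(=O)OC)CC(=O)O)cc(OC)c1OCc1ccccc1 | intermediate
5 | (3S)-4-[4-(benzyloxy)-3,5-dimethoxyphenyl]-3-(hydroxymethyl)butanoic acid | COc1cc(C[C@H](CO)CC(=O)O)cc(OC)c1OCc1ccccc1 | intermediate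
6 | (4S)-4-[4-(benzyloxy)-3,5-dimethoxybenzyl]dihydrofuran-2(3H)-one | COc1cc(C[C@@H]2COC(=O)C2)cc(OC)c1OCc1ccccc1 | intermediate
7 | (3R,4S)-4-[4-(benzyloxy)-3,5-dimethoxybenzyl]-3-{[4-(benzyloxy)-3,5-dimethoxyphenyl](hydroxy)methyl}dihydrofuran-2(3H)-one, carbinol centre as epimer mixture | O=C1OC[C@@H](Cc2cc(OC)c(OCc3ccccc3)c(OC)c2)[C@@H]1C(O)c1cc(OC)c(OCc2ccccc2)c(OC)c1 | intermediate
8 | (2S,3S)-2-{[4-(benzyloxy)-3,5-dimethoxyphenyl](hydroxy)methyl}-3-[4-(benzyloxy)-3,5-dimethoxybenzyl]butane-1,4-diol, carbinol centre as epimer mixture | OC[C@@H](Cc1cc(OC)c(OCc2ccccc2)c(OC)c1)[C@@H](CO)C(O)c1cc(OC)c(OCc2ccccc2)c(OC)c1 | intermediate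
9 | [(2R,3S,4S)-2-[4-(benzyloxy)-3,5-dimethoxyphenyl]-4-[4-(benzyloxy)-3,5-dimethoxybenzyl]tetrahydrofuran-3-yl]methanol | OC[C@H]1[C@H](c2cc(OC)c(OCc3ccccc3)c(OC)c2)OC[C@H]1Cc1cc(OC)c(OCc2ccccc2)c(OC)c1 | intermediate
10 | [(2R,3S,4S)-2-[4-(benzyloxy)-3,5-dimethoxyphenyl]-4-[4-(benzyloxy)-3,5-dimethoxybenzyl]tetrahydrofuran-3-yl]methyl hydrogen sulfate | OS(=O)(=O)OC[C@H]1[C@H](c2cc(OC)c(OCc3ccccc3)c(OC)c2)OC[C@H]1Cc1cc(OC)c(OCc2ccccc2)c(OC)c1 | intermediate
11 | [(2R,3S,4S)-4-(4-hydroxy-3,5-dimethoxybenzyl)-2-(4-hydroxy-3,5-dimethoxyphenyl)tetrahydrofuran-3-yl]methyl hydrogen sulfate | OS(=O)(=O)OC[C@H]1[C@H](c2cc(OC)c(O)c(OC)c2)OC[C@H]1Cc1cc(OC)c(O)c(OC)c1 | intermediate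
12 | (2S,3S)-2-[(3,5-dimethoxy-4-oxocyclohexa-2,5-dien-1-ylidene)methyl]-4-hydroxy-3-(4-hydroxy-3,5-dimethoxybenzyl)butyl hydrogen sulfate | OC[C@@H](Cc1cc(OC)c(O)c(OC)c1)[C@@H](COS(=O)(=O)O)C=C1C=C(OC)C(=O)C(OC)=C1 | intermediate
13 | [(1R,2S,3S)-7-hydroxy-1-(4-hydroxy-3,5-dimethoxyphenyl)-3-(hydroxymethyl)-6,8-dimethoxy-1,2,3,4-tetrahydronaphthalen-2-yl]methyl hydrogen sulfate | COc1cc([C@@H]2c3c(cc(OC)c(O)c3OC)C[C@H](CO)[C@H]2COS(=O)(=O)O)cc(OC)c1O | target

Total step count: 9. Longest linear sequence: 9 steps (1 to 13; the second equivalent of 1 enters at step 4).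

Steps most likely to fail

Step 9. With free phenols and a sulfate monoester in acid, solvolysis of the sulfate or intermolecular capture of the quinone methide may outrun the intramolecular C–C closure. The fallback closes ring B before debenzylation, through the para-alkoxybenzyl cation instead of the quinone methide. It sets out from 10: BF3·OEt2 (3 equiv) in CH2Cl2 at −40 to 0 °C should open the ether ring and give [(1R,2S,3S)-7-(benzyloxy)-1-[4-(benzyloxy)-3,5-dimethoxyphenyl]-3-(hydroxymethyl)-6,8-dimethoxy-1,2,3,4-tetrahydronaphthalen-2-yl]methyl hydrogen sulfate F1. Hydrogenolysis (H2, Pd/C, MeOH) then comes back to the route at 13. F1 has no benzylic C–O bond, so this detour also removes the chemoselectivity demand of step 8.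

Step 6. Capture of the C7' cation by ring A carbon may compete with capture by O9, which would lose the distinction between the two hydroxymethyl groups. The fallback lets the C–C closure happen on purpose and tells the two groups apart by size. It sets out from 8: BF3·OEt2 in CH2Cl2 at −20 °C should give [(1R,2S,3S)-7-(benzyloxy)-1-[4-(benzyloxy)-3,5-dimethoxyphenyl]-6,8-dimethoxy-1,2,3,4-tetrahydronaphthalene-2,3-diyl]dimethanol F2. TBDPSCl (1.0 equiv) with imidazole at −20 °C should silylate the less hindered O9–H, whose neighbour is the ring CH2 while O9' is flanked by the aryl-bearing carbon, to give the 3-(silyloxymethyl) alcohol F3. SO3·pyridine then gives its 2-ylmethyl hydrogen sulfate F4, and H2 over Pd/C gives the bisphenol silyl ether sulfate F5. Bu4NF in THF removes the silyl group and comes back to the route at 13.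

Step 2. The crowded trialkoxyaryl substrate may give insufficient enantiofacial selectivity, or the opposite sense to the one assumed. The fallback replaces catalyst control by resolution. It sets out from 3: hydrogenation with achiral [Rh(cod)(dppb)]BF4 gives racemic 4-[4-(benzyloxy)-3,5-dimethoxyphenyl]-3-(methoxycarbonyl)butanoic acid F6. Crystallisation with 1-phenylethylamine (the enantiomer whose salt with the (S)-acid proves less soluble) should give the (S)-acid 1-phenylethylammonium salt F7. Aqueous HCl liberates the acid and comes back to the route at 4.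

Further compounds
F1 | step 9 | [(1R,2S,3S)-7-(benzyloxy)-1-[4-(benzyloxy)-3,5-dimethoxyphenyl]-3-(hydroxymethyl)-6,8-dimethoxy-1,2,3,4-tetrahydronaphthalen-2-yl]methyl hydrogen sulfate | COc1cc([C@@H]2c3c(cc(OC)c(OCc4ccccc4)c3OC)C[C@H](CO)[C@H]2COS(=O)(=O)O)cc(OC)c1OCc1ccccc1
F2 | step 6 | [(1R,2S,3S)-7-(benzyloxy)-1-[4-(benzyloxy)-3,5-dimethoxyphenyl]-6,8-dimethoxy-1,2,3,4-tetrahydronaphthalene-2,3-diyl]dimethanol | COc1cc([C@@H]2c3c(cc(OC)c(OCc4ccccc4)c3OC)C[C@H](CO)[C@H]2CO)cc(OC)c1OCc1ccccc1
F3 | step 6 | [(1R,2S,3S)-7-(benzyloxy)-1-[4-(benzyloxy)-3,5-dimethoxyphenyl]-3-{[tert-butyl(diphenyl)silyl]oxymethyl}-6,8-dimethoxy-1,2,3,4-tetrahydronaphthalen-2-yl]methanol | COc1cc([C@@H]2c3c(cc(OC)c(OCc4ccccc4)c3OC)C[C@H](CO[Si](c4ccccc4)(c4ccccc4)C(C)(C)C)[C@H]2CO)cc(OC)c1OCc1ccccc1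
F4 | step 6 | [(1R,2S,3S)-7-(benzyloxy)-1-[4-(benzyloxy)-3,5-dimethoxyphenyl]-3-{[tert-butyl(diphenyl)silyl]oxymethyl}-6,8-dimethoxy-1,2,3,4-tetrahydronaphthalen-2-yl]methyl hydrogen sulfate | COc1cc([C@@H]2c3c(cc(OC)c(OCc4ccccc4)c3OC)C[C@H](CO[Si](c4ccccc4)(c4ccccc4)C(C)(C)C)[C@H]2COS(=O)(=O)O)cc(OC)c1OCc1ccccc1
F5 | step 6 | [(1R,2S,3S)-3-{[tert-butyl(diphenyl)silyl]oxymethyl}-7-hydroxy-1-(4-hydroxy-3,5-dimethoxyphenyl)-6,8-dimethoxy-1,2,3,4-tetrahydronaphthalen-2-yl]methyl hydrogen sulfate | COc1cc([C@@H]2c3c(cc(OC)c(O)c3OC)C[C@H](CO[Si](c4ccccc4)(c4ccccc4)C(C)(C)C)[C@H]2COS(=O)(=O)O)cc(OC)c1O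
F6 | step 2 | racemic 4-[4-(benzyloxy)-3,5-dimethoxyphenyl]-3-(methoxycarbonyl)butanoic acid | COC(=O)C(CC(=O)O)Cc1cc(OC)c(OCc2ccccc2)c(OC)c1
F7 | step 2 | 1-phenylethylammonium (3S)-4-[4-(benzyloxy)-3,5-dimethoxyphenyl]-3-(methoxycarbonyl)butanoate, hand of the amine not drawn | COc1cc(C[C@H](C(=O)OC)CC(=O)[O-])cc(OC)c1OCc1ccccc1.CC([NH3+])c1ccccc1
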